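**Retrosynthetic overview**
- The target is (2S)-6-geranyl-5-hydroxy-7,3',4'-trimethoxyflavanone. The geranyl chain is cut at the C6–CH2 bond (Stille coupling of a 6-iodide); the iodide comes from iodination ortho to the chelated 5-OH, and the 5-OH from hydrogenolysis of a 5-O-(3,4-dimethoxybenzyl) ether.
- Feature the strategy rests on: C2 of ring C is a benzylic methine bonded to O1 and to the C3 methylene that sits alpha to the C4 ketone. Cutting C2–C3 gives a C3 carbene and an aryl–O–CH2–aryl ether, so ring C is made by carbene insertion into an O-benzylic C–H bond.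
- The diazoketone precursor carries two identical 3,4-dimethoxybenzyl ethers flanking the diazoacetyl group. Either arm gives the same flavanone, and the unused arm protects O5.
- The precursor comes from 2',6'-dihydroxy-4'-methoxyacetophenone by double benzylation, trifluoroacetylation and deacylative diazo transfer.
- Ring order: rings A and B are bought; ring C is the only ring formed (step 4). The geranyl chain goes on last because its alkenes would intercept the carbene.

Key step: step 4

Assumption: Rh2(PTTL)4 is used as whichever enantiomer delivers the 2S product in step 4.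

**Route**

Step 1
Reactants: 1 2',6'-dihydroxy-4'-methoxyacetophenone; 2 3,4-dimethoxybenzyl chloride (2.4 equiv)
Product: 3 1-[2,6-bis(3,4-dimethoxybenzyloxy)-4-methoxyphenyl]ethanone
Conditions: K2CO3, KI (cat.), DMF, 70 °C
Reagents that add atoms: none
Why: Double Williamson etherification; the reactive benzylic chloride (iodide-catalysed) and heating in DMF should also alkylate the second, hydrogen-bonded phenol.

Step 2
Reactants: 3 1-[2,6-bis(3,4-dimethoxybenzyloxy)-4-methoxyphenyl]ethanone
Product: 4 1-[2,6-bis(3,4-dimethoxybenzyloxy)-4-methoxyphenyl]-4,4,4-trifluorobutane-1,3-dione (crude, used directly)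
Conditions: LiN(SiMe3)2, THF, −78 °C; CF3CO2CH2CF3, −78 °C; 5% aq HCl work-up
Reagents that add atoms: 2,2,2-trifluoroethyl trifluoroacetate, O=C(OCC(F)(F)F)C(F)(F)F
Why: Crossed Claisen condensation of the methyl ketone lithium enolate with the activated trifluoroacetate ester; the methyl group is the only enolisable position, and the acidic diketone product drives the acylation to completion.

Step 3
Reactants: 4 1-[2,6-bis(3,4-dimethoxybenzyloxy)-4-methoxyphenyl]-4,4,4-trifluorobutane-1,3-dione
Product: 5 1-[2,6-bis(3,4-dimethoxybenzyloxy)-4-methoxyphenyl]-2-diazoethanone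
Conditions: MsN3, Et3N, H2O (1 equiv), MeCN, rt
Reagents that add atoms: methanesulfonyl azide, CS(=O)(=O)N=[N+]=[N-]
Why: Regitz diazo transfer in its detrifluoroacetylative (Danheiser) form; the diketone enolate attacks the sulfonyl azide and the trifluoroacetyl group leaves as the N-sulfonyl amide, which should give the terminal diazoketone under conditions that the benzyl ethers tolerate.

Step 4
Reactants: 5 1-[2,6-bis(3,4-dimethoxybenzyloxy)-4-methoxyphenyl]-2-diazoethanone
Product: 6 (2S)-5-(3,4-dimethoxybenzyloxy)-2-(3,4-dimethoxyphenyl)-7-methoxychroman-4-one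
Conditions: Rh2(PTTL)4 (dirhodium tetrakis[N-phthaloyl-tert-leucinate], 2 mol%, the enantiomer that gives (2S)-6 being chosen by trial), toluene, 4 Å MS, 0 °C, slow addition of 5
Reagents that add atoms: none
Why: The divalent-rhodium carboxylate dimer extrudes N2 from 5 to give an electrophilic rhodium carbene at the future C3, which takes up a hydride-like hydrogen from an aryl–O–CH2–aryl methylene with concerted C–C bond formation through a three-centre transition state, joining C3 to C2 (intramolecular carbene C–H insertion, the known dirhodium-carboxylate route from 2-alkoxyaryl diazoketones to chroman-4-ones). Ring C closes in the 1,6-mode (six-membered, O1 inside the ring) because the 1,5-position is the ether oxygen and carries no hydrogen, and the C–H bond that is reached is activated both by O1 and by the electron-rich 3,4-dimethoxyphenyl group. The C2 stereocentre is set by the catalyst: the chiral carboxylate ligands should let the carbene reach only one of the two enantiotopic benzylic hydrogens, giving the 2S product. The selectivity needed is insertion over attack of the carbene on the ether oxygen (oxonium ylide, then 1,2-shift of the benzyl group to a benzofuranone); the two ortho substituents twist the diazoacetyl group out of the arene plane, so the carbene sits over the OCH2 group and not in line with the in-plane oxygen lone pair, and a non-polar solvent with a bulky carboxylate catalyst disfavours the charge-separated ylide. The two benzyl arms are symmetry-equivalent, so insertion into either gives 6 and the arm left over protects O5.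

Step 5
Reactants: 6 (2S)-5-(3,4-dimethoxybenzyloxy)-2-(3,4-dimethoxyphenyl)-7-methoxychroman-4-one
Product: 7 (2S)-2-(3,4-dimethoxyphenyl)-5-hydroxy-7-methoxychroman-4-one
Conditions: H2 (1 atm), 10% Pd/C, EtOAc, rt
Reagents that add atoms: none
Why: Catalytic hydrogenolysis of the primary benzylic aryl ether under neutral conditions; the cyclic secondary C2–O1 bond reacts more slowly, no acid or base is present to open ring C, and so C2 should keep its configuration (the reaction is stopped once 6 is consumed).

Step 6
Reactants: 7 (2S)-2-(3,4-dimethoxyphenyl)-5-hydroxy-7-methoxychroman-4-one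
Product: 8 (2S)-2-(3,4-dimethoxyphenyl)-5-hydroxy-6-iodo-7-methoxychroman-4-one
Conditions: BnMe3N+ ICl2− (1.05 equiv), CaCO3, CH2Cl2–MeOH, rt
Reagents that add atoms: benzyltrimethylammonium dichloroiodate, C[N+](C)(C)Cc1ccccc1.Cl[I-]Cl
Why: Electrophilic aromatic iodination; this mild reagent attacks only the phenolic ring A, and in 5-hydroxy-7-alkoxy chromanone and flavone systems it is expected to substitute C6, ortho to the chelated 5-OH, rather than C8, while the buffered medium leaves C2 untouched.

Step 7
Reactants: 9 geranyl chloride, (2E)-1-chloro-3,7-dimethylocta-2,6-diene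
Product: 10 tributyl[(2E)-3,7-dimethylocta-2,6-dien-1-yl]stannane
Conditions: Bu3SnH, LiN(iPr)2 (commercial solution), THF, 0 °C; then 9, −78 °C → rt
Reagents that add atoms: tributyltin hydride, CCCC[SnH](CCCC)CCCC
Why: SN2 displacement of the primary allylic chloride by tributylstannyllithium at the unhindered carbon, which should keep the E double bond in place; the chloride is preferred over the bromide because it is less prone to halogen–metal exchange and homocoupling.

Step 8
Reactants: 8 (2S)-2-(3,4-dimethoxyphenyl)-5-hydroxy-6-iodo-7-methoxychroman-4-one; 10 tributyl[(2E)-3,7-dimethylocta-2,6-dien-1-yl]stannane (1.5 equiv)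
Product: 11 (2S)-2-(3,4-dimethoxyphenyl)-6-[(2E)-3,7-dimethylocta-2,6-dien-1-yl]-5-hydroxy-7-methoxychroman-4-one
Conditions: Pd(PPh3)4 (10 mol%), degassed DMF, 80 °C
Reagents that add atoms: none
Why: Stille coupling; the aryl iodide adds oxidatively to zerovalent palladium, the allyl group is transferred from tin, and reductive elimination at the less hindered primary allyl terminus should give the linear E-geranyl arene under base-free conditions that spare the flavanone stereocentre.

**Compound list**
1 | 2',6'-dihydroxy-4'-methoxyacetophenone | CC(=O)c1c(O)cc(OC)cc1O | starting material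
2 | 3,4-dimethoxybenzyl chloride | COc1ccc(CCl)cc1OC | starting material
3 | 1-[2,6-bis(3,4-dimethoxybenzyloxy)-4-methoxyphenyl]ethanone | COc1cc(OCc2ccc(OC)c(OC)c2)c(C(C)=O)c(OCc2ccc(OC)c(OC)c2)c1 | intermediate
4 | 1-[2,6-bis(3,4-dimethoxybenzyloxy)-4-methoxyphenyl]-4,4,4-trifluorobutane-1,3-dione | COc1cc(OCc2ccc(OC)c(OC)c2)c(C(=O)CC(=O)C(F)(F)F)c(OCc2ccc(OC)c(OC)c2)c1 | intermediate
5 | 1-[2,6-bis(3,4-dimethoxybenzyloxy)-4-methoxyphenyl]-2-diazoethanone | COc1cc(OCc2ccc(OC)c(OC)c2)c(C(=O)C=[N+]=[N-])c(OCc2ccc(OC)c(OC)c2)c1 | intermediate
6 | (2S)-5-(3,4-dimethoxybenzyloxy)-2-(3,4-dimethoxyphenyl)-7-methoxychroman-4-one | COc1ccc([C@@H]2CC(=O)c3c(cc(OC)cc3OCc3ccc(OC)c(OC)c3)O2)cc1OC | intermediate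
7 | (2S)-2-(3,4-dimethoxyphenyl)-5-hydroxy-7-methoxychroman-4-one | COc1ccc([C@@H]2CC(=O)c3c(O)cc(OC)cc3O2)cc1OC | intermediate
8 | (2S)-2-(3,4-dimethoxyphenyl)-5-hydroxy-6-iodo-7-methoxychroman-4-one | COc1ccc([C@@H]2CC(=O)c3c(cc(OC)c(I)c3O)O2)cc1OC | intermediate
9 | geranyl chloride, (2E)-1-chloro-3,7-dimethylocta-2,6-diene | CC(C)=CCC/C(C)=C/CCl | starting material
10 | tributyl[(2E)-3,7-dimethylocta-2,6-dien-1-yl]stannane | CC(C)=CCC/C(C)=C/C[Sn](CCCC)(CCCC)CCCC | intermediate
11 | (2S)-2-(3,4-dimethoxyphenyl)-6-[(2E)-3,7-dimethylocta-2,6-dien-1-yl]-5-hydroxy-7-methoxychroman-4-one | COc1ccc([C@@H]2CC(=O)c3c(cc(OC)c(C/C=C(\C)CCC=C(C)C)c3O)O2)cc1OC | target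

**Step count**
Total: 8 steps. Longest linear sequence: 7 steps (steps 1, 2, 3, 4, 5, 6 and 8; step 7 is a one-step side branch).

**Steps most likely to fail**

Step 4. The carbene may be captured by the ether oxygen (oxonium ylide, then 1,2-shift of the benzyl group) or dimerise instead of inserting, or the catalyst may discriminate the two benzylic hydrogens poorly. Fallback: form ring C by enantioselective conjugate arylation of a chromone. Setting out from 1, mono-etherification with 2 (1.0 equiv, K2CO3, acetone, reflux; the second hydroxyl stays locked in its hydrogen bond to the ketone) would give 1-[2-hydroxy-6-(3,4-dimethoxybenzyloxy)-4-methoxyphenyl]ethanone F1. Condensation with N,N-dimethylformamide dimethyl acetal (toluene, 90 °C) would give the enaminone (E)-3-(dimethylamino)-1-[2-hydroxy-6-(3,4-dimethoxybenzyloxy)-4-methoxyphenyl]prop-2-en-1-one F2. This should close with loss of dimethylamine (cat. p-TsOH, CH2Cl2, rt) to 5-(3,4-dimethoxybenzyloxy)-7-methoxy-4H-chromen-4-one F3. Asymmetric 1,4-addition of 3,4-dimethoxyphenylboronic acid (Pd(OCOCF3)2, t-BuPyOX ligand of the enantiomer that gives 2S, NH4PF6, H2O, ClCH2CH2Cl, 60 °C) would then deliver 6, where the route is rejoined.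

Step 8. The allyl unit may be transferred through its tertiary terminus to give the branched isomer, may lose its E geometry by isomerisation of the allylpalladium intermediate, or C2 may racemise by reversible opening of ring C on prolonged heating. Fallback: reverse the polarity of the coupling. Setting out from 8, Miyaura borylation (B2pin2, PdCl2(dppf), KOAc, dioxane, 80 °C) would give (2S)-2-(3,4-dimethoxyphenyl)-5-hydroxy-7-methoxy-6-(4,4,5,5-tetramethyl-1,3,2-dioxaborolan-2-yl)chroman-4-one F5. Suzuki–Miyaura allylation with geranyl bromide (Pd(PPh3)4, KF, THF–H2O, 50 °C) follows; here the geranyl group enters as an allylpalladium electrophile formed with retention of the E geometry and is arylated at its unhindered terminus, which would give 11 directly.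

Step 6. Iodination may go to C8, or twice (C6 and C8), instead of cleanly to C6. Fallback: deliver the chain from the 5-oxygen and use neither halogen nor palladium. Setting out from 7, Mitsunobu etherification of the chelated phenol with geraniol (PPh3, diisopropyl azodicarboxylate, THF, 0 °C → rt) would give (2S)-2-(3,4-dimethoxyphenyl)-5-[(2E)-3,7-dimethylocta-2,6-dien-1-yloxy]-7-methoxychroman-4-one F4. Acidic clay (Montmorillonite K10, CH2Cl2, 0 °C) should then promote the 1,3-shift of the allyl group from oxygen to the neighbouring carbon through a tight ion pair. C6 is the only free position ortho to O5, so this would give 11 directly.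

**Further compounds**
F1 | step 4 | 1-[2-hydroxy-6-(3,4-dimethoxybenzyloxy)-4-methoxyphenyl]ethanone | CC(=O)c1c(O)cc(OC)cc1OCc1ccc(OC)c(OC)c1
F2 | step 4 | (E)-3-(dimethylamino)-1-[2-hydroxy-6-(3,4-dimethoxybenzyloxy)-4-methoxyphenyl]prop-2-en-1-one | CN(C)/C=C/C(=O)c1c(O)cc(OC)cc1OCc1ccc(OC)c(OC)c1
F3 | step 4 | 5-(3,4-dimethoxybenzyloxy)-7-methoxy-4H-chromen-4-one | O=c1ccoc2cc(OC)cc(OCc3ccc(OC)c(OC)c3)c12
F4 | step 6 | (2S)-2-(3,4-dimethoxyphenyl)-5-[(2E)-3,7-dimethylocta-2,6-dien-1-yloxy]-7-methoxychroman-4-one | COc1ccc([C@@H]2CC(=O)c3c(cc(OC)cc3OC/C=C(\C)CCC=C(C)C)O2)cc1OC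
F5 | step 8 | (2S)-2-(3,4-dimethoxyphenyl)-5-hydroxy-7-methoxy-6-(4,4,5,5-tetramethyl-1,3,2-dioxaborolan-2-yl)chroman-4-one | COc1ccc([C@@H]2CC(=O)c3c(cc(OC)c(B4OC(C)(C)C(C)(C)O4)c3O)O2)cc1OC
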